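**Plan**

1. Locants are carotenoid numbers within each half (ring C1–C6, dihydrofuran CH carbons C7 and C8, chain C9–C15). Ring A is the end without hydroxyl, ring B the 3-hydroxy end.
2. Retrosynthesis: the chain is cut at both C11=C12 bonds (Wittig, C15 + C10 + C15). Each end group is then cut at C1–C2 and C5–C6, which opens the cyclohexane and the dihydrofuran together.
3. Enabling feature: the C6=C7 alkene is exocyclic to the cyclohexane, endocyclic in the dihydrofuran and flanked by quaternary C1. It is the remnant of a C7=C6=C1Me2 allene that has reacted at its distal bond, and O–C5 on quaternary C5 marks a 1-alkoxy diene terminus. O, C8 and C7 form a three-atom tether, so one intramolecular Diels–Alder reaction of an acyclic dienyl ether closes both rings; the 3-silyloxy group that activates the diene becomes the C3 oxygen.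
4. Forward: C8 carbinol by asymmetric alkynylation → allenol → dienyl ether → bicyclic ketones (both C5 epimers) → ring B C15 salt (ketone reduction) and ring A C15 salt (C3 deoxygenation) → two Wittig reactions on the C10 dialdehyde.
5. Stereochemistry: C8 (S in both halves) by reagent control in step 1. C5 is set in the cycloaddition, where both epimers are wanted (5S for ring B, 5R for ring A). C3 of ring B comes from substrate-controlled hydride delivery; alkene geometry from the building blocks and thermal Z→E equilibration.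

Key step: step 6

Assumption: in step 1 the (S,S)-ligand is taken to give the (R)-carbinol, by analogy with the facial sense of Me2Zn/ProPhenol additions to other aldehydes; the sense is checked on 3 by Mosher ester analysis and, if reversed, the (R,R)-ligand is used with nothing else changed.

**Route**

Step 1
Reactants: 1 (2E)-3-methyl-4-oxobut-2-en-1-yl acetate; 2 2-[(2-methylbut-3-yn-2-yl)oxy]oxane
Product: 3 (2E,4R)-4-hydroxy-3,7-dimethyl-7-(oxan-2-yloxy)oct-2-en-5-yn-1-yl acetate (both epimers at the acetal carbon)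
Conditions: Me2Zn (3 equiv), (S,S)-ProPhenol (10 mol%), Ph3PO (20 mol%), PhMe, 4 °C; aq. NH4Cl
Reagents that add atoms: none
Why: Catalytic asymmetric alkynylation of an aldehyde (zinc alkynylide addition under ProPhenol control), a reaction type that performs well with α-branched enals; the ligand differentiates the aldehyde faces and so sets C8 (R here only because the alkyne outranks the alkene).

Step 2
Reactants: 3
Product: 4 (2E,4S)-3,7-dimethylocta-2,5,6-triene-1,4-diol
Conditions: LiAlH4 (3 equiv), Et2O, 0 °C to reflux; aq. potassium sodium tartrate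
Reagents that add atoms: none
Why: SN2′-type reductive allene synthesis from a 4-alkoxyalk-2-yn-1-ol: hydroxyl-directed trans-hydroalumination puts aluminium on C6 and 1,2-elimination of the tertiary oxanyloxy group gives the 1,1-dimethylallene, the acetate being cleaved in the same operation and C8 left untouched (the descriptor becomes S only through the changed CIP ranks).

Step 3
Reactants: 4
Product: 5 (2E,4S)-1-{[tert-butyl(dimethyl)silyl]oxy}-3,7-dimethylocta-2,5,6-trien-4-ol
Conditions: TBSCl (1.05 equiv), imidazole, CH2Cl2, −20 °C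
Reagents that add atoms: tert-butyldimethylsilyl chloride, CC(C)(C)[Si](C)(C)Cl
Why: Selective silylation of a primary alcohol; the hindered, doubly allylic secondary hydroxyl should react far more slowly.

Step 4
Reactants: 5; 6 pent-3-yn-2-one
Product: 7 (3E)-4-{[(2E,4S)-1-{[tert-butyl(dimethyl)silyl]oxy}-3,7-dimethylocta-2,5,6-trien-4-yl]oxy}pent-3-en-2-one
Conditions: PMe3 (20 mol%), CH2Cl2, 0 °C to rt
Reagents that add atoms: none
Why: Phosphine-catalysed oxa-Michael addition of an alcohol to an ynone, which should give the thermodynamically favoured (E)-β-alkoxy enone (oxygen trans to the acetyl group) under neutral conditions that spare the allene and the silyl ether.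

Step 5
Reactants: 7
Product: 9 tert-butyl{[(2E,4S)-4-{[(2E)-4-{[tert-butyl(dimethyl)silyl]oxy}penta-2,4-dien-2-yl]oxy}-3,7-dimethylocta-2,5,6-trien-1-yl]oxy}dimethylsilane, via lithium dienolate 8 (not isolated)
Conditions: LiN(i-Pr)2, THF, −78 °C; TBSCl, DMPU, −78 to 0 °C; cold pentane/aq. NaHCO3, filtration through basic Al2O3
Reagents that add atoms: tert-butyldimethylsilyl chloride, CC(C)(C)[Si](C)(C)Cl
Why: Kinetic deprotonation of a vinylogous ester takes place at the α′ methyl group, and O-silylation of the cross-conjugated enolate gives the 1-alkoxy-3-silyloxy diene with the enol ether geometry unchanged (silyl enol ether formation).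

Step 6
Reactants: 9
Product: 10 tert-butyl{[(2S,7aS)-2-[(2E)-4-{[tert-butyl(dimethyl)silyl]oxy}but-2-en-2-yl]-4,4,7a-trimethyl-2,4,5,7a-tetrahydro-1-benzofuran-6-yl]oxy}dimethylsilane (5S,8S; methyl and side chain trans) and 11 its (2S,7aR) epimer (5R,8S; methyl and side chain cis), carried on as the mixture
Conditions: PhMe (0.02 M), BHT (cat.), Et3N (1 mol%), 70 °C, silylated glass
Reagents that add atoms: none
Why: Thermal, concerted but asynchronous [4π+2π] cycloaddition (intramolecular Diels–Alder reaction) in which the (E)-1-alkoxy-3-silyloxy diene C2=C3–C4=C5 adds across the distal C6=C1 bond of the allene, so that C5–C6 and C1–C2 form together and the proximal C7=C6 bond is left as the ring alkene. The closest known reaction type is the intramolecular Diels–Alder reaction of allenyl ethers and of allenecarboxanilides, in which a three-atom tether ending at the proximal allene carbon likewise forces reaction at the terminal allene bond, even with furan or benzene rings as the diene. The cyclohexene ring is closed by the [4+2] itself through a boat-like six-membered transition state, and the dihydrofuran ring closes as the tether ring (O, C8, C7) of a fused (type 1) intramolecular cycloaddition when C5 bonds to the allene centre C6, whose reacting p-lobe lies in the plane of the forming five-membered ring. The only new stereocentre is C5; it is set relative to C8 by whether the C8 side chain sits on the face of the inside C5 methyl or of C4, a contact across the ring oxygen that should be small with a mild preference for 10, and no preference is needed because 10 is the precursor of ring B and 11 that of ring A. What the step does need is chemoselectivity for the distal allene bond and for cycloaddition over [3,3] shift of the allyl vinyl ether arrays: the tether secures the first (the proximal bond would give an oxetane), and the low barrier of this tether topology should secure the second by letting the reaction run near 70 °C, where such shifts are slow. Regiochemistry is fixed by the tether and by the (E)-enol ether, which places the ether oxygen outside and the methyl inside the s-cis diene, and the allene brings no axial chirality because C1 carries two identical methyls.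

Step 7
Reactants: 10 and 11 (mixture from step 6)
Product: 12 (2S,7aS)-2-[(2E)-4-hydroxybut-2-en-2-yl]-4,4,7a-trimethyl-2,4,5,7a-tetrahydro-1-benzofuran-6(7H)-one and 13 its (2S,7aR) epimer, separated by chromatography on Et3N-deactivated silica
Conditions: Bu4NF (3 equiv), AcOH (3 equiv), THF, 0 °C to rt
Reagents that add atoms: none
Why: Fluoride-mediated desilylation turns the silyl enol ether into the C3 ketone and frees the primary alcohol; the acetic acid buffer protonates the enolate at once, so β-elimination of the poorly aligned C5 oxygen should not set in, and the C5 epimers are separable as diastereomeric ketones.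

Step 8
Reactants: 12
Product: 14 (2S,6R,7aS)-2-[(2E)-4-hydroxybut-2-en-2-yl]-4,4,7a-trimethyl-2,4,5,6,7,7a-hexahydro-1-benzofuran-6-ol (3R,5S,8S)
Conditions: LiBH(s-Bu)3 (2.5 equiv), THF, −78 °C; then H2O
Reagents that add atoms: none
Why: Substrate-controlled ketone reduction: the axial C5 methyl (the ring oxygen is held in the plane of C6=C7) and the syn-axial C1 methyl block the axial trajectory, so the bulky hydride should attack equatorially and give the axial alcohol cis to the C5 methyl, which is 3R.

Step 9
Reactants: 14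
Product: 16 {(2E)-3-[(2S,6R,7aS)-6-hydroxy-4,4,7a-trimethyl-2,4,5,6,7,7a-hexahydro-1-benzofuran-2-yl]but-2-en-1-yl}(triphenyl)phosphonium bromide, via allylic bromide 15 (not isolated)
Conditions: CBr4 (1.05 equiv), PPh3 (1.1 equiv), CH2Cl2, −20 °C; then PPh3 (1.5 equiv), 0 °C to rt
Reagents that add atoms: carbon tetrabromide, BrC(Br)(Br)Br; triphenylphosphine, c1ccccc1P(c1ccccc1)c1ccccc1
Why: Appel bromination should select the primary allylic hydroxyl over the hindered axial secondary one, and the bromide is quaternised in the same flask by SN2 attack of PPh3, which avoids HBr-based salt formation that would ionise the doubly allylic C8–O bond.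

Step 10
Reactants: 13
Product: 17 N′-{(2S,7aR)-2-[(2E)-4-hydroxybut-2-en-2-yl]-4,4,7a-trimethyl-2,4,5,7a-tetrahydro-1-benzofuran-6(7H)-ylidene}-4-methylbenzenesulfonohydrazide
Conditions: TsNHNH2 (1.2 equiv), EtOH, 4 Å molecular sieves, 40 °C
Reagents that add atoms: 4-methylbenzenesulfonohydrazide, Cc1ccc(cc1)S(=O)(=O)NN
Why: Tosylhydrazone formation on an unhindered cyclohexanone needs no acid catalyst, so the acid-labile C8–O bond is not put at risk.

Step 11
Reactants: 17
Product: 19 (2E)-3-[(2S,7aR)-4,4,7a-trimethyl-2,4,5,6,7,7a-hexahydro-1-benzofuran-2-yl]but-2-en-1-ol (5R,8S), via N-borylhydrazine 18 (not isolated)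
Conditions: catecholborane (3.5 equiv), CHCl3, 0 °C; then NaOAc·3H2O, 60 °C
Reagents that add atoms: none
Why: Tosylhydrazone reduction (a mild counterpart of the Wolff–Kishner reduction): hydride addition to C=N and acetate-induced loss of sulfinate give a monoalkyl diazene that loses N2 to leave CH2 at C3, the remote alkenes cannot transpose, and the hydroxyl is borylated only until work-up.

Step 12
Reactants: 19
Product: 21 {(2E)-3-[(2S,7aR)-4,4,7a-trimethyl-2,4,5,6,7,7a-hexahydro-1-benzofuran-2-yl]but-2-en-1-yl}(triphenyl)phosphonium bromide, via allylic bromide 20 (not isolated)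
Conditions: CBr4 (1.05 equiv), PPh3 (1.1 equiv), CH2Cl2, −20 °C; then PPh3 (1.5 equiv), 0 °C to rt
Reagents that add atoms: carbon tetrabromide, BrC(Br)(Br)Br; triphenylphosphine, c1ccccc1P(c1ccccc1)c1ccccc1
Why: The same non-acidic Appel bromination and quaternisation as in step 9, here with a single hydroxyl.

Step 13
Reactants: 21; 22 (2E,4E,6E)-2,7-dimethylocta-2,4,6-trienedial (fourfold excess)
Product: 24 (2E,4E,6E,8E,10E)-2,7-dimethyl-11-[(2S,7aR)-4,4,7a-trimethyl-2,4,5,6,7,7a-hexahydro-1-benzofuran-2-yl]dodeca-2,4,6,8,10-pentaenal, via 11Z aldehyde 23 (not isolated)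
Conditions: NaOMe (1.1 equiv), CH2Cl2/MeOH, 0 °C to rt; then n-heptane, 90 °C, dark, N2
Reagents that add atoms: none
Why: Wittig olefination of the semi-stabilised allylic ylide with one aldehyde group of the dialdehyde in excess forms C11=C12 without acid, and the hindered 11Z isomer should revert thermally to the all-E polyene.

Step 14
Reactants: 24; 16
Product: 26 (3R,5S,8S,5′R,8′S)-5,8:5′,8′-diepoxy-5,8,5′,8′-tetrahydro-β,β-caroten-3-ol (the target; unprimed locants for the hydroxylated half), via 11Z carotenoid 25 (not isolated)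
Conditions: NaOMe (1.2 equiv), CH2Cl2/MeOH, 0 °C to rt; then n-heptane, 90 °C, dark, N2; crystallisation
Reagents that add atoms: none
Why: A second Wittig olefination joins the two halves; the free secondary hydroxyl is tolerated, no acid touches the two C8–O bonds, and thermal Z→E equilibration followed by crystallisation should give the all-E isomer.

**Compound list**

1 | (2E)-3-methyl-4-oxobut-2-en-1-yl acetate | CC(=O)OC/C=C(\C)C=O | starting material
2 | 2-[(2-methylbut-3-yn-2-yl)oxy]oxane | C#CC(C)(C)OC1CCCCO1 | starting material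
3 | (2E,4R)-4-hydroxy-3,7-dimethyl-7-(oxan-2-yloxy)oct-2-en-5-yn-1-yl acetate | CC(=O)OC/C=C(\C)[C@@H](O)C#CC(C)(C)OC1CCCCO1 | intermediate
4 | (2E,4S)-3,7-dimethylocta-2,5,6-triene-1,4-diol | OC/C=C(\C)[C@@H](O)C=C=C(C)C | intermediate
5 | (2E,4S)-1-{[tert-butyl(dimethyl)silyl]oxy}-3,7-dimethylocta-2,5,6-trien-4-ol | CC(C)(C)[Si](C)(C)OC/C=C(\C)[C@@H](O)C=C=C(C)C | intermediate
6 | pent-3-yn-2-one | CC#CC(C)=O | starting material
7 | (3E)-4-{[(2E,4S)-1-{[tert-butyl(dimethyl)silyl]oxy}-3,7-dimethylocta-2,5,6-trien-4-yl]oxy}pent-3-en-2-one | CC(C)(C)[Si](C)(C)OC/C=C(\C)[C@@H](O/C(C)=C/C(C)=O)C=C=C(C)C | intermediate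
8 | lithium (3E)-4-{[(2E,4S)-1-{[tert-butyl(dimethyl)silyl]oxy}-3,7-dimethylocta-2,5,6-trien-4-yl]oxy}penta-1,3-dien-2-olate | CC(C)(C)[Si](C)(C)OC/C=C(\C)[C@@H](O/C(C)=C/C(=C)[O-])C=C=C(C)C.[Li+] | intermediate (not isolated)
9 | tert-butyl{[(2E,4S)-4-{[(2E)-4-{[tert-butyl(dimethyl)silyl]oxy}penta-2,4-dien-2-yl]oxy}-3,7-dimethylocta-2,5,6-trien-1-yl]oxy}dimethylsilane | CC(C)(C)[Si](C)(C)OC/C=C(\C)[C@@H](O/C(C)=C/C(=C)O[Si](C)(C)C(C)(C)C)C=C=C(C)C | intermediate
10 | tert-butyl{[(2S,7aS)-2-[(2E)-4-{[tert-butyl(dimethyl)silyl]oxy}but-2-en-2-yl]-4,4,7a-trimethyl-2,4,5,7a-tetrahydro-1-benzofuran-6-yl]oxy}dimethylsilane | CC(C)(C)[Si](C)(C)OC/C=C(\C)[C@@H]1C=C2C(C)(C)CC(O[Si](C)(C)C(C)(C)C)=C[C@]2(C)O1 | intermediate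
11 | (2S,7aR) epimer of 10 | CC(C)(C)[Si](C)(C)OC/C=C(\C)[C@@H]1C=C2C(C)(C)CC(O[Si](C)(C)C(C)(C)C)=C[C@@]2(C)O1 | intermediate
12 | (2S,7aS)-2-[(2E)-4-hydroxybut-2-en-2-yl]-4,4,7a-trimethyl-2,4,5,7a-tetrahydro-1-benzofuran-6(7H)-one | OC/C=C(\C)[C@@H]1C=C2C(C)(C)CC(=O)C[C@]2(C)O1 | intermediate
13 | (2S,7aR)-2-[(2E)-4-hydroxybut-2-en-2-yl]-4,4,7a-trimethyl-2,4,5,7a-tetrahydro-1-benzofuran-6(7H)-one | OC/C=C(\C)[C@@H]1C=C2C(C)(C)CC(=O)C[C@@]2(C)O1 | intermediate
14 | (2S,6R,7aS)-2-[(2E)-4-hydroxybut-2-en-2-yl]-4,4,7a-trimethyl-2,4,5,6,7,7a-hexahydro-1-benzofuran-6-ol | OC/C=C(\C)[C@@H]1C=C2C(C)(C)C[C@@H](O)C[C@]2(C)O1 | intermediate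
15 | (2S,6R,7aS)-2-[(2E)-4-bromobut-2-en-2-yl]-4,4,7a-trimethyl-2,4,5,6,7,7a-hexahydro-1-benzofuran-6-ol | BrC/C=C(\C)[C@@H]1C=C2C(C)(C)C[C@@H](O)C[C@]2(C)O1 | intermediate (not isolated)
16 | {(2E)-3-[(2S,6R,7aS)-6-hydroxy-4,4,7a-trimethyl-2,4,5,6,7,7a-hexahydro-1-benzofuran-2-yl]but-2-en-1-yl}(triphenyl)phosphonium bromide | c1ccccc1[P+](c1ccccc1)(c1ccccc1)C/C=C(\C)[C@@H]1C=C2C(C)(C)C[C@@H](O)C[C@]2(C)O1.[Br-] | intermediate
17 | N′-{(2S,7aR)-2-[(2E)-4-hydroxybut-2-en-2-yl]-4,4,7a-trimethyl-2,4,5,7a-tetrahydro-1-benzofuran-6(7H)-ylidene}-4-methylbenzenesulfonohydrazide | OC/C=C(\C)[C@@H]1C=C2C(C)(C)CC(=NNS(=O)(=O)c3ccc(C)cc3)C[C@@]2(C)O1 | intermediate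
18 | N-(1,3,2-benzodioxaborol-2-yl)-N-(C3 of the ring A bicycle)-N′-tosylhydrazine, hydroxyl carried as its catecholboronate (C3 unspecified) | B1(Oc2ccccc2O1)OC/C=C(\C)[C@@H]1C=C2C(C)(C)CC(N(B3Oc4ccccc4O3)NS(=O)(=O)c3ccc(C)cc3)C[C@@]2(C)O1 | intermediate (not isolated)
19 | (2E)-3-[(2S,7aR)-4,4,7a-trimethyl-2,4,5,6,7,7a-hexahydro-1-benzofuran-2-yl]but-2-en-1-ol | OC/C=C(\C)[C@@H]1C=C2C(C)(C)CCC[C@@]2(C)O1 | intermediate
20 | (2S,7aR)-2-[(2E)-4-bromobut-2-en-2-yl]-4,4,7a-trimethyl-2,4,5,6,7,7a-hexahydro-1-benzofuran | BrC/C=C(\C)[C@@H]1C=C2C(C)(C)CCC[C@@]2(C)O1 | intermediate (not isolated)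
21 | {(2E)-3-[(2S,7aR)-4,4,7a-trimethyl-2,4,5,6,7,7a-hexahydro-1-benzofuran-2-yl]but-2-en-1-yl}(triphenyl)phosphonium bromide | c1ccccc1[P+](c1ccccc1)(c1ccccc1)C/C=C(\C)[C@@H]1C=C2C(C)(C)CCC[C@@]2(C)O1.[Br-] | intermediate
22 | (2E,4E,6E)-2,7-dimethylocta-2,4,6-trienedial | O=C/C(C)=C/C=C/C=C(\C)C=O | starting material
23 | (2E,4E,6E,8Z,10E) isomer of 24 (11Z in carotenoid numbering) | CC(/C=C\C=C(/C)[C@@H]1C=C2C(C)(C)CCC[C@@]2(C)O1)=C\C=C\C=C(C)\C=O | intermediate (not isolated)
24 | (2E,4E,6E,8E,10E)-2,7-dimethyl-11-[(2S,7aR)-4,4,7a-trimethyl-2,4,5,6,7,7a-hexahydro-1-benzofuran-2-yl]dodeca-2,4,6,8,10-pentaenal | CC(/C=C/C=C(\C)[C@@H]1C=C2C(C)(C)CCC[C@@]2(C)O1)=C\C=C\C=C(C)\C=O | intermediate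
25 | 11Z isomer of 26 at the newly formed double bond of the ring B half | CC(/C=C/C=C(\C)[C@@H]1C=C2C(C)(C)CCC[C@@]2(C)O1)=C\C=C\C=C(C)\C=C/C=C(\C)[C@@H]1C=C2C(C)(C)C[C@@H](O)C[C@]2(C)O1 | intermediate (not isolated)
26 | (3R,5S,8S,5′R,8′S)-5,8:5′,8′-diepoxy-5,8,5′,8′-tetrahydro-β,β-caroten-3-ol | CC(/C=C/C=C(\C)[C@@H]1C=C2C(C)(C)CCC[C@@]2(C)O1)=C\C=C\C=C(C)\C=C\C=C(/C)[C@@H]1C=C2C(C)(C)C[C@@H](O)C[C@]2(C)O1 | target

**Step count**

Total: 14 steps. Longest linear sequence: 12 steps (steps 1–7 and 10–14).

**Steps most likely to fail**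

Step 6. The two faces of C5 may be taken very unevenly, so that one of the two end groups is starved; any need for more heat would add loss of 9 by [3,3] shift. The fallback sets C5 under thermodynamic control instead of in the cycloaddition. It sets out from whichever ketone is in surplus (12 or 13). DBU in THF at 40 °C should open the β-alkoxy ketone by retro-oxa-Michael elimination to (4Z)-4-[(2S,3E)-2,5-dihydroxy-3-methylpent-3-en-1-ylidene]-3,5,5-trimethylcyclohex-2-en-1-one F1. Its C8 hydroxyl adds back to C5 of the dienone from either face (5-exo oxa-Michael addition) and C8 is not touched. The re-formed mixture is separated again, and the route is rejoined at the scarce epimer (13 or 12).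

Step 4. Conjugate addition of the hindered, doubly allylic alcohol to an internal ynone may be slow, and the phosphine may isomerise or oligomerise 6 instead. The fallback replaces conjugate addition by vinylic substitution. Pentane-2,4-dione with oxalyl chloride and catalytic DMF gives (3E)-4-chloropent-3-en-2-one F2. The sodium alkoxide of 5 (NaH, THF, 0 °C) should then displace chloride by addition–elimination with the E geometry kept. This sets out from 5 and comes back at 7.

Step 1. Facial discrimination may be poor with the bulky tertiary propargylic ether, or may run in the unwanted sense. The fallback replaces asymmetric addition by asymmetric reduction and sets out from 1 and 2. The lithium acetylide of 2 (n-BuLi, THF, −78 °C) adds to 1 to give racemic (2E)-4-hydroxy-3,7-dimethyl-7-(oxan-2-yloxy)oct-2-en-5-yn-1-yl acetate F3. MnO2 in CH2Cl2 oxidises it to (2E)-3,7-dimethyl-7-(oxan-2-yloxy)-4-oxooct-2-en-5-yn-1-yl acetate F4. Corey–Bakshi–Shibata reduction with the (R)-methyl oxazaborolidine and catecholborane (alkynyl as the small group, α-methylalkenyl as the large one) should then return the (R)-carbinol, and the route is rejoined at 3.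

**Further compounds**

F1 | step 6 | (4Z)-4-[(2S,3E)-2,5-dihydroxy-3-methylpent-3-en-1-ylidene]-3,5,5-trimethylcyclohex-2-en-1-one | CC1=CC(=O)CC(C)(C)/C1=C/[C@H](O)/C(C)=C/CO
F2 | step 4 | (3E)-4-chloropent-3-en-2-one | C/C(Cl)=C\C(C)=O
F3 | step 1 | racemic (2E)-4-hydroxy-3,7-dimethyl-7-(oxan-2-yloxy)oct-2-en-5-yn-1-yl acetate | CC(=O)OC/C=C(\C)C(O)C#CC(C)(C)OC1CCCCO1
F4 | step 1 | (2E)-3,7-dimethyl-7-(oxan-2-yloxy)-4-oxooct-2-en-5-yn-1-yl acetate | CC(=O)OC/C=C(\C)C(=O)C#CC(C)(C)OC1CCCCO1
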